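**Retrosynthetic overview**

1. The target is the O–C(para) ether of two (S)-curcuphenol units. Both benzylic stereocentres are drawn from one reagent, secondary boronic ester (S)-8, made by sparteine-mediated lithiation–borylation of ethyl 2,4,6-triisopropylbenzoate with homoprenyl-Bpin.
2. Key disconnection: the C1(ring A)–CH(CH3) bond, ortho to the phenolic oxygen on C6 of ring A (the hydroquinone-type ring). It is made by a stereoretentive 1,2-metallate shift in the boronate formed from ortho-lithiated aryloxybenzotriazole 22 and (S)-8.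
3. Enabling feature: the C6–OH of ring A next to C1. Worn as C6–O–N1(benzotriazole), it acidifies C1–H and its weak N–O bond turns ring A into a phenoxenium equivalent; it is expelled in the key step itself, so the free phenol appears without a deprotection.
4. Precursor 22 comes from boronic acid 21 (Chan–Lam with HOBt), 21 from bromide 18 (Br–Li exchange, borate), and 18 from Ullmann etherification of (S)-curcuphenol 16 with 4-bromo-1-iodo-2-methylbenzene.
5. 16 comes from the same boronate coupling on m-tolyl ether 11. No ring is constructed: both benzene rings are bought; ring B is dressed first, ring A last.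

Key step: step 9

Assumption: (+)-sparteine and anhydrous 1-hydroxybenzotriazole are taken as purchasable; ring A is numbered C1 (carbon that receives the side chain) to C6 (phenol carbon), with the aryloxy group on C3 and the methyl group on C4.

**Route**

Step 1
Reactants: 1 5-bromo-2-methylpent-2-ene
Product: 3 2-(4-methylpent-3-en-1-yl)-4,4,5,5-tetramethyl-1,3,2-dioxaborolane, via (4-methylpent-3-en-1-yl)magnesium bromide 2 (not isolated)
Conditions: Mg, THF, rt to 45 °C; then i-PrOBpin, THF, −78 °C to rt; aq. NH4Cl
Reagents that add atoms: 2-isopropoxy-4,4,5,5-tetramethyl-1,3,2-dioxaborolane, CC(C)OB1OC(C)(C)C(C)(C)O1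
Why: Grignard formation and borylation with an alkoxyboronate is the standard entry to primary alkyl pinacol boronic esters, and the trisubstituted alkene is inert to it.

Step 2
Reactants: 4 2,4,6-triisopropylbenzoic acid
Product: 5 ethyl 2,4,6-triisopropylbenzoate
Conditions: EtI, K2CO3, DMF, 50 °C
Reagents that add atoms: iodoethane, CCI
Why: Carboxylate O-alkylation (SN2 at the ethyl carbon) is not slowed by the steric shielding of the 2,6-diisopropyl acyl carbon.

Step 3
Reactants: 5 ethyl 2,4,6-triisopropylbenzoate; 3 2-(4-methylpent-3-en-1-yl)-4,4,5,5-tetramethyl-1,3,2-dioxaborolane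
Product: 8 4,4,5,5-tetramethyl-2-[(2S)-6-methylhept-5-en-2-yl]-1,3,2-dioxaborolane, via (R)-1-lithioethyl triisopropylbenzoate 6 (not isolated), via lithium boronate complex 7 (not isolated)
Conditions: s-BuLi, (+)-sparteine, Et2O, −78 °C; then 3, −78 °C; then reflux (35 °C); aq. NH4Cl
Reagents that add atoms: none
Why: In this sparteine-mediated lithiation–borylation (1,2-metallate rearrangement), s-BuLi/(+)-sparteine should remove the pro-R hydrogen of the OCH2 group to give (R)-6, boron is taken up with retention, and the anti-periplanar shift of the homoprenyl group with loss of the triisopropylbenzoate inverts that carbon, which sets the (S)-configured C–B centre.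

Step 4
Reactants: 9 (3-methylphenyl)boronic acid; 10 1-hydroxy-1H-benzotriazole
Product: 11 1-(3-methylphenoxy)-1H-benzotriazole
Conditions: Cu(OAc)2 (20 mol %), pyridine, 4 Å MS, CH2Cl2, air, rt
Reagents that add atoms: none
Why: Chan–Lam oxidative copper coupling of an arylboronic acid with an N-hydroxy heterocycle forms the aryl–O–N linkage at room temperature, as it does with N-hydroxyphthalimide.

Step 5
Reactants: 11 1-(3-methylphenoxy)-1H-benzotriazole; 8 4,4,5,5-tetramethyl-2-[(2S)-6-methylhept-5-en-2-yl]-1,3,2-dioxaborolane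
Product: 16 (S)-curcuphenol [5-methyl-2-[(2S)-6-methylhept-5-en-2-yl]phenol], via ortho-lithiated aryloxybenzotriazole 12 (not isolated), via lithium boronate complex 13 (not isolated), via 6-boryl-cyclohexa-2,4-dienone 14 (not isolated), via aryl pinacol borate 15 (not isolated)
Conditions: LDA, THF, −78 °C; then 8, −78 °C to rt; aq. NH4Cl
Reagents that add atoms: none
Why: This is the enantiospecific sp2–sp3 coupling of an ortho-lithiated O-benzotriazolyl phenol with a secondary boronic ester: the O–N group directs lithiation to the ortho carbon not flanked by the methyl group, the boronate undergoes a stereoretentive 1,2-shift as benzotriazolide leaves, and a 1,3-boryl shift to oxygen rearomatises the ring, so the (S)-centre of 8 is carried over unchanged.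

Step 6
Reactants: 16 (S)-curcuphenol; 17 4-bromo-1-iodo-2-methylbenzene
Product: 18 4-bromo-2-methyl-1-{5-methyl-2-[(2S)-6-methylhept-5-en-2-yl]phenoxy}benzene
Conditions: CuI (10 mol %), picolinic acid (20 mol %), K3PO4, DMSO, 80 °C
Reagents that add atoms: none
Why: The Ullmann-type copper/picolinic acid diaryl ether synthesis tolerates ortho substituents on both partners, and the C–I bond should react well ahead of the C–Br bond, which stays as the handle for the next step.

Step 7
Reactants: 18 4-bromo-2-methyl-1-{5-methyl-2-[(2S)-6-methylhept-5-en-2-yl]phenoxy}benzene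
Product: 21 (3-methyl-4-{5-methyl-2-[(2S)-6-methylhept-5-en-2-yl]phenoxy}phenyl)boronic acid, via aryllithium 19 (not isolated), via lithium aryl(triisopropoxy)borate 20 (not isolated)
Conditions: n-BuLi, THF, −78 °C; then B(Oi-Pr)3, −78 °C to rt; 1 M HCl, 0 °C
Reagents that add atoms: triisopropyl borate, CC(C)OB(OC(C)C)OC(C)C; water, O
Why: Bromine–lithium exchange at −78 °C is faster than any deprotonation of the diaryl ether, and borate trapping followed by mild hydrolysis is the standard route to an arylboronic acid.

Step 8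
Reactants: 21 (3-methyl-4-{5-methyl-2-[(2S)-6-methylhept-5-en-2-yl]phenoxy}phenyl)boronic acid; 10 1-hydroxy-1H-benzotriazole
Product: 22 1-(3-methyl-4-{5-methyl-2-[(2S)-6-methylhept-5-en-2-yl]phenoxy}phenoxy)-1H-benzotriazole
Conditions: Cu(OAc)2 (20 mol %), pyridine, 4 Å MS, CH2Cl2, air, rt
Reagents that add atoms: none
Why: The Chan–Lam O-arylation of step 4 is repeated on a boronic acid without ortho substituents; the diaryl ether and both trisubstituted alkenes are inert to Cu(II)/pyridine/air at room temperature.

Step 9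
Reactants: 22 1-(3-methyl-4-{5-methyl-2-[(2S)-6-methylhept-5-en-2-yl]phenoxy}phenoxy)-1H-benzotriazole; 8 4,4,5,5-tetramethyl-2-[(2S)-6-methylhept-5-en-2-yl]-1,3,2-dioxaborolane
Product: 27 5-methyl-2-[(2S)-6-methylhept-5-en-2-yl]-4-{5-methyl-2-[(2S)-6-methylhept-5-en-2-yl]phenoxy}phenol (target), via C1-lithiated aryloxybenzotriazole 23 (not isolated), via lithium boronate complex 24 (not isolated), via 6-boryl-cyclohexa-2,4-dienone 25 (not isolated), via aryl pinacol borate 26 (not isolated)
Conditions: LDA, THF, −78 °C; then 8 (1.3 equiv), −78 °C to rt; aq. NH4Cl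
Reagents that add atoms: none
Why: LDA removes the C1–H of ring A to give 23, which adds to the boron of 8 to form boronate 24; on warming, the secondary alkyl group shifts from boron to C1 while the weak N–O bond breaks heterolytically (benzotriazolide leaves, ring A acting as a phenoxenium equivalent), giving 6-alkyl-6-boryl-cyclohexa-2,4-dienone 25, whose 1,3-boryl shift from carbon to oxygen rearomatises ring A to borate 26, hydrolysed on work-up. The closest known reaction type is the enantiospecific sp2–sp3 coupling of ortho-lithiated O-benzotriazolyl phenols (and of para-lithiated phenolates under Bi(V) or sulfurane activation) with secondary and tertiary pinacol boronic esters, here applied to a fully elaborated diaryl ether. No ring is closed. The benzylic stereocentre is not created but transferred: the migrating carbon keeps its configuration in the concerted 1,2-metallate shift, so (S)-8 delivers the (S)-centre on ring A, and the (S)-centre already on ring B is not touched by base or boron. The step needs site-selective lithiation at C1 (over C5, over C2 next to the diaryl ether oxygen, and over ring B), which is secured by the stronger acidifying and chelating O–N(benzotriazole) group on C6 and by the methyl group that flanks C5, and it needs boron capture at −78 °C before loss of LiOBt to an aryne can compete. Because both stereocentres come from the same batch of 8, the minor enantiomer of 8 is channelled mainly into the (R,S)/(S,R) diastereomers, so the enantiomeric purity of 27 should exceed that of 8 (Horeau-type amplification).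

**Compound list**

1 | 5-bromo-2-methylpent-2-ene | CC(C)=CCCBr | starting material
2 | (4-methylpent-3-en-1-yl)magnesium bromide | CC(C)=CCC[Mg]Br | intermediate (not isolated)
3 | 2-(4-methylpent-3-en-1-yl)-4,4,5,5-tetramethyl-1,3,2-dioxaborolane | CC(C)=CCCB1OC(C)(C)C(C)(C)O1 | intermediate
4 | 2,4,6-triisopropylbenzoic acid | CC(C)c1cc(C(C)C)c(C(=O)O)c(C(C)C)c1 | starting material
5 | ethyl 2,4,6-triisopropylbenzoate | CCOC(=O)c1c(C(C)C)cc(C(C)C)cc1C(C)C | intermediate
6 | (R)-1-lithioethyl 2,4,6-triisopropylbenzoate, as its (+)-sparteine complex | C[C@@H]([Li])OC(=O)c1c(C(C)C)cc(C(C)C)cc1C(C)C | intermediate (not isolated)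
7 | lithium boronate complex of 6 with 3 | C[C@@H]([B-]1(CCC=C(C)C)OC(C)(C)C(C)(C)O1)OC(=O)c1c(C(C)C)cc(C(C)C)cc1C(C)C.[Li+] | intermediate (not isolated)
8 | 4,4,5,5-tetramethyl-2-[(2S)-6-methylhept-5-en-2-yl]-1,3,2-dioxaborolane | CC(C)=CCC[C@H](C)B1OC(C)(C)C(C)(C)O1 | intermediate
9 | (3-methylphenyl)boronic acid | Cc1cccc(B(O)O)c1 | starting material
10 | 1-hydroxy-1H-benzotriazole (anhydrous) | On1nnc2ccccc21 | starting material
11 | 1-(3-methylphenoxy)-1H-benzotriazole | Cc1cccc(On2nnc3ccccc32)c1 | intermediate
12 | [2-(1H-benzotriazol-1-yloxy)-4-methylphenyl]lithium | [Li]c1ccc(C)cc1On1nnc2ccccc21 | intermediate (not isolated)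
13 | lithium boronate complex of 12 with 8 | CC(C)=CCC[C@H](C)[B-]1(c2ccc(C)cc2On2nnc3ccccc32)OC(C)(C)C(C)(C)O1.[Li+] | intermediate (not isolated)
14 | 3-methyl-6-[(2S)-6-methylhept-5-en-2-yl]-6-(4,4,5,5-tetramethyl-1,3,2-dioxaborolan-2-yl)cyclohexa-2,4-dien-1-one (configuration at C6 undefined, transient) | CC(C)=CCC[C@H](C)C1(B2OC(C)(C)C(C)(C)O2)C=CC(C)=CC1=O | intermediate (not isolated)
15 | 4,4,5,5-tetramethyl-2-{5-methyl-2-[(2S)-6-methylhept-5-en-2-yl]phenoxy}-1,3,2-dioxaborolane | CC(C)=CCC[C@H](C)c1ccc(C)cc1OB1OC(C)(C)C(C)(C)O1 | intermediate (not isolated)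
16 | (S)-curcuphenol, 5-methyl-2-[(2S)-6-methylhept-5-en-2-yl]phenol | CC(C)=CCC[C@H](C)c1ccc(C)cc1O | intermediate
17 | 4-bromo-1-iodo-2-methylbenzene | Cc1cc(Br)ccc1I | starting material
18 | 4-bromo-2-methyl-1-{5-methyl-2-[(2S)-6-methylhept-5-en-2-yl]phenoxy}benzene | CC(C)=CCC[C@H](C)c1ccc(C)cc1Oc1ccc(Br)cc1C | intermediate
19 | (3-methyl-4-{5-methyl-2-[(2S)-6-methylhept-5-en-2-yl]phenoxy}phenyl)lithium | CC(C)=CCC[C@H](C)c1ccc(C)cc1Oc1ccc([Li])cc1C | intermediate (not isolated)
20 | lithium (3-methyl-4-{5-methyl-2-[(2S)-6-methylhept-5-en-2-yl]phenoxy}phenyl)triisopropoxyborate | CC(C)=CCC[C@H](C)c1ccc(C)cc1Oc1ccc([B-](OC(C)C)(OC(C)C)OC(C)C)cc1C.[Li+] | intermediate (not isolated)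
21 | (3-methyl-4-{5-methyl-2-[(2S)-6-methylhept-5-en-2-yl]phenoxy}phenyl)boronic acid | CC(C)=CCC[C@H](C)c1ccc(C)cc1Oc1ccc(B(O)O)cc1C | intermediate
22 | 1-(3-methyl-4-{5-methyl-2-[(2S)-6-methylhept-5-en-2-yl]phenoxy}phenoxy)-1H-benzotriazole | CC(C)=CCC[C@H](C)c1ccc(C)cc1Oc1ccc(On2nnc3ccccc32)cc1C | intermediate
23 | [2-(1H-benzotriazol-1-yloxy)-4-methyl-5-{5-methyl-2-[(2S)-6-methylhept-5-en-2-yl]phenoxy}phenyl]lithium | CC(C)=CCC[C@H](C)c1ccc(C)cc1Oc1cc([Li])c(On2nnc3ccccc32)cc1C | intermediate (not isolated)
24 | lithium boronate complex of 23 with 8 | CC(C)=CCC[C@H](C)c1ccc(C)cc1Oc1cc([B-]2(OC(C)(C)C(C)(C)O2)[C@@H](C)CCC=C(C)C)c(On2nnc3ccccc32)cc1C.[Li+] | intermediate (not isolated)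
25 | 3-methyl-6-[(2S)-6-methylhept-5-en-2-yl]-4-{5-methyl-2-[(2S)-6-methylhept-5-en-2-yl]phenoxy}-6-(4,4,5,5-tetramethyl-1,3,2-dioxaborolan-2-yl)cyclohexa-2,4-dien-1-one (configuration at C6 undefined, transient) | CC(C)=CCC[C@H](C)c1ccc(C)cc1OC1=CC(B2OC(C)(C)C(C)(C)O2)([C@@H](C)CCC=C(C)C)C(=O)C=C1C | intermediate (not isolated)
26 | pinacol borate of the target phenol, 4,4,5,5-tetramethyl-2-(aryloxy)-1,3,2-dioxaborolane | CC(C)=CCC[C@H](C)c1ccc(C)cc1Oc1cc([C@@H](C)CCC=C(C)C)c(OB2OC(C)(C)C(C)(C)O2)cc1C | intermediate (not isolated)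
27 | 5-methyl-2-[(2S)-6-methylhept-5-en-2-yl]-4-{5-methyl-2-[(2S)-6-methylhept-5-en-2-yl]phenoxy}phenol (CNP0354307.1) | CC(C)=CCC[C@H](C)c1cc(Oc2cc(C)ccc2[C@@H](C)CCC=C(C)C)c(C)cc1O | target

**Step count and risks**

Total step count: 9. Longest linear sequence: 7 steps (steps 1, 3, 5, 6, 7, 8, 9).

Steps most likely to fail:

1. Step 9. Deprotonation may occur at the wrong site of the polyfunctional diaryl ether, or the ortho-lithiated species may lose LiOBt to an aryne before boron capture, so that the boronate never forms or rearranges in low conversion. The fallback sets out from 21 and comes back to the route at 27; it replaces the internal N–O trigger by an external electrophile on a protected phenol. Oxidation of 21 (H2O2, NaOH, THF/H2O, 0 °C) should give 3-methyl-4-{5-methyl-2-[(2S)-6-methylhept-5-en-2-yl]phenoxy}phenol F1, which MOMCl/i-Pr2NEt converts into the methoxymethyl ether F2. Directed ortho-metalation of F2 (n-BuLi, TMEDA, THF, 0 °C) at the carbon para to the methyl group gives the aryllithium F3, which adds to 8 at −78 °C to give the lithium boronate complex F4. NBS at −78 °C then attacks the electron-rich ring of F4 (far more nucleophilic than the trisubstituted alkenes), which induces the stereoretentive 1,2-shift and boron/bromide elimination to the MOM-protected target F5. HCl in MeOH at rt releases 27.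

2. Step 5. Lithiation may partly take place at the carbon between the oxygen and the methyl group, or the aryllithium may decompose before capture, giving regioisomeric or no coupling product. The fallback sets out from 3 and comes back at 16; it builds the benzylic centre from the carbinol side (lithiation–borylation then protodeboronation). Commercial 1-(2-methoxy-4-methylphenyl)ethanone (CC(=O)c1ccc(C)cc1OC) is reduced by Corey–Bakshi–Shibata reduction ((R)-Me-CBS, BH3·SMe2) to (S)-1-(2-methoxy-4-methylphenyl)ethanol F6 and carbamoylated (i-Pr2NCOCl, Et3N, reflux) to the N,N-diisopropylcarbamate F7. s-BuLi (Et2O, −78 °C) gives with retention the tertiary benzylic lithium compound F8, which takes up 3 with retention to form the boronate complex F9. The homoprenyl group then shifts with inversion at carbon to give the tertiary boronic ester F10, and stereoretentive protodeboronation (CsF, H2O, dioxane, or TBAF·3H2O) gives (S)-curcuphenol methyl ether F11. NaSEt in DMF at 130 °C cleaves the methyl ether to 16 without touching the alkene.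

3. Step 6. The coupling of two ortho-substituted partners may be slow enough that oxidative addition at the C–Br bond competes, leading to double etherification or oligomers. The fallback sets out from 17 (and 16) and comes back at 18; it replaces copper catalysis by a metal-free hypervalent iodine arylation. 17 is oxidised with mCPBA/TsOH·H2O in the presence of 1,3,5-trimethoxybenzene to (4-bromo-2-methylphenyl)(2,4,6-trimethoxyphenyl)iodonium tosylate F12. The potassium phenoxide of 16 (t-BuOK, THF/toluene, rt) is then arylated by F12 through ligand coupling, in which the ortho-methyl aryl group is transferred and the trimethoxyphenyl group stays on iodine, giving 18 with the bromide untouched.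

**Further compounds**

F1 | step 9 | 3-methyl-4-{5-methyl-2-[(2S)-6-methylhept-5-en-2-yl]phenoxy}phenol | CC(C)=CCC[C@H](C)c1ccc(C)cc1Oc1ccc(O)cc1C
F2 | step 9 | 4-(methoxymethoxy)-2-methyl-1-{5-methyl-2-[(2S)-6-methylhept-5-en-2-yl]phenoxy}benzene | CC(C)=CCC[C@H](C)c1ccc(C)cc1Oc1ccc(OCOC)cc1C
F3 | step 9 | [2-(methoxymethoxy)-4-methyl-5-{5-methyl-2-[(2S)-6-methylhept-5-en-2-yl]phenoxy}phenyl]lithium | CC(C)=CCC[C@H](C)c1ccc(C)cc1Oc1cc([Li])c(OCOC)cc1C
F4 | step 9 | lithium boronate complex of F3 with 8 | CC(C)=CCC[C@H](C)c1ccc(C)cc1Oc1cc([B-]2(OC(C)(C)C(C)(C)O2)[C@@H](C)CCC=C(C)C)c(OCOC)cc1C.[Li+]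
F5 | step 9 | methoxymethyl ether of the target | CC(C)=CCC[C@H](C)c1ccc(C)cc1Oc1cc([C@@H](C)CCC=C(C)C)c(OCOC)cc1C
F6 | step 5 | (S)-1-(2-methoxy-4-methylphenyl)ethanol | C[C@H](O)c1ccc(C)cc1OC
F7 | step 5 | (S)-1-(2-methoxy-4-methylphenyl)ethyl N,N-diisopropylcarbamate | C[C@H](OC(=O)N(C(C)C)C(C)C)c1ccc(C)cc1OC
F8 | step 5 | 1-lithio-1-(2-methoxy-4-methylphenyl)ethyl N,N-diisopropylcarbamate | C[C@]([Li])(OC(=O)N(C(C)C)C(C)C)c1ccc(C)cc1OC
F9 | step 5 | lithium boronate complex of F8 with 3 | C[C@]([B-]1(CCC=C(C)C)OC(C)(C)C(C)(C)O1)(OC(=O)N(C(C)C)C(C)C)c1ccc(C)cc1OC.[Li+]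
F10 | step 5 | 2-[(2S)-2-(2-methoxy-4-methylphenyl)-6-methylhept-5-en-2-yl]-4,4,5,5-tetramethyl-1,3,2-dioxaborolane | CC(C)=CCC[C@](B1OC(C)(C)C(C)(C)O1)(C)c1ccc(C)cc1OC
F11 | step 5 | (S)-curcuphenol methyl ether, 2-methoxy-4-methyl-1-[(2S)-6-methylhept-5-en-2-yl]benzene | CC(C)=CCC[C@H](C)c1ccc(C)cc1OC
F12 | step 6 | (4-bromo-2-methylphenyl)(2,4,6-trimethoxyphenyl)iodonium 4-methylbenzenesulfonate | Cc1cc(Br)ccc1[I+]c1c(OC)cc(OC)cc1OC.Cc1ccc(S(=O)(=O)[O-])cc1
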